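**Retrosynthetic overview** (C1 = lactone carbonyl, C5 = ring carbinol, C7/C9/C11 = chain carbinols, C20 = terminal CH3)
1. Endgame: global deprotection; C2=C3 by E1cB loss of a C3 silyloxy group from the saturated lactone; the lactone ring (O–C1…C5) by oxidative lactonisation of a C1/C5 1,5-diol.
2. The C5 and C9 carbinols come from a 7-hydroxy-5,9-diketone: C7–OH is 1,3-anti to both, so one hydroxyl-directed anti reduction sets both centres.
3. Key disconnection C8–C9: a dithiane-stabilised C9 carbanion, released by a 1,4-Brook shift of silicon from C9 to O11, opens the oxirane ring C7–C8–O7 of the C1–C8 half at C8. Enabling feature: C9 sits between two CH2 groups (C8, C10) whose far neighbours C7 and C11 both carry oxygen (array O7–C7–C8–C9–C10–C11–O11), so C9 maps onto a one-carbon acyl dianion linchpin that joins two terminal oxirane rings.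
4. The C1–C8 oxirane comes from 1,3-dithiane (C5), a C1–C4 oxirane and (R)-epichlorohydrin (C6–C8) by two Corey–Seebach alkylations; the C10–C20 oxirane comes from (R)-epichlorohydrin and an octyl Grignard reagent.
5. Ring order: temporary dithiane rings at C5 (step 3) and C9 (step 6), both removed in step 7; then the lactone ring (step 10); then a temporary 7,9-acetonide ring (step 11, removed in step 13).

Key step: step 6

Assumption: (2S)-2-[2-(benzyloxy)ethyl]oxirane is taken as a purchasable single enantiomer; its stereocentre becomes C3, which is erased in step 12, so its configuration only keeps the intermediates single diastereomers.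

**Step 1**
Reactants: 1 (R)-epichlorohydrin; 2 n-octylmagnesium chloride
Product: 3 (2R)-1-chloroundecan-2-ol
Conditions: CuI (10 mol%), THF, −40 to 0 °C; dilute aq HCl work-up
Reagents that add atoms: none
Why: Copper-catalysed Grignard opening of the oxirane by SN2 attack at its unsubstituted CH2 carbon leaves the C–O stereocentre (future C11) untouched, so the chlorohydrin should keep the (R) configuration.

**Step 2**
Reactants: 3 (2R)-1-chloroundecan-2-ol
Product: 4 (2R)-2-nonyloxirane
Conditions: NaOH (powdered), Et2O, rt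
Reagents that add atoms: none
Why: Intramolecular Williamson etherification (3-exo-tet displacement of chloride by the alkoxide) breaks no bond at the stereocentre, so the configuration is retained.

**Step 3**
Reactants: 5 1,3-dithiane; 6 (2S)-2-[2-(benzyloxy)ethyl]oxirane
Product: 8 (2S)-4-(benzyloxy)-1-(1,3-dithian-2-yl)butan-2-ol, via 2-lithio-1,3-dithiane 7 (not isolated)
Conditions: n-BuLi, THF, −30 °C; then 6, −30 to 0 °C; H2O quench
Reagents that add atoms: none
Why: Corey–Seebach alkylation in which 2-lithio-1,3-dithiane opens the monosubstituted oxirane by SN2 attack at its unsubstituted CH2 carbon, so the C–O stereocentre (future C3) is untouched and the future C5 enters at the masked-ketone oxidation level.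

**Step 4**
Reactants: 8 (2S)-4-(benzyloxy)-1-(1,3-dithian-2-yl)butan-2-ol
Product: 9 2-[(2S)-4-(benzyloxy)-2-(tert-butyldimethylsilyloxy)butyl]-1,3-dithiane
Conditions: TBSCl, imidazole, DMF, rt
Reagents that add atoms: tert-butyldimethylsilyl chloride (TBSCl), CC(C)(C)[Si](C)(C)Cl
Why: Imidazole-promoted silylation of the secondary alcohol installs the silyl ether that protects O3 through the organolithium steps and later serves as the leaving group of step 12.

**Step 5**
Reactants: 9 2-[(2S)-4-(benzyloxy)-2-(tert-butyldimethylsilyloxy)butyl]-1,3-dithiane; 1 (R)-epichlorohydrin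
Product: 12 2-[(2S)-4-(benzyloxy)-2-(tert-butyldimethylsilyloxy)butyl]-2-[(2R)-oxiran-2-ylmethyl]-1,3-dithiane, via dithiane carbanion 10 (not isolated), via chloro alkoxide 11 (not isolated)
Conditions: t-BuLi, THF/HMPA (10:1), −78 °C; then 1 (1.5 equiv), −78 °C to rt
Reagents that add atoms: none
Why: Corey–Seebach alkylation of the 2-substituted dithiane, in which t-BuLi removes the dithiane C2 proton, carbanion 10 opens epichlorohydrin at the oxirane CH2 and not at CH2Cl, and alkoxide 11 closes onto CH2Cl on warming (3-exo-tet), so that the C7 stereocentre is carried over unchanged into a new terminal (R)-oxirane.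

**Step 6**
Reactants: 13 2-(tert-butyldimethylsilyl)-1,3-dithiane; 4 (2R)-2-nonyloxirane; 12 2-[(2S)-4-(benzyloxy)-2-(tert-butyldimethylsilyloxy)butyl]-2-[(2R)-oxiran-2-ylmethyl]-1,3-dithiane
Product: 17 (2S)-1-{2-[(2S)-4-(benzyloxy)-2-(tert-butyldimethylsilyloxy)butyl]-1,3-dithian-2-yl}-3-{2-[(2R)-2-(tert-butyldimethylsilyloxy)undecyl]-1,3-dithian-2-yl}propan-2-ol, via silyl lithiodithiane 14 (not isolated), via alkoxide 15 (not isolated), via relay carbanion 16 (not isolated)
Conditions: t-BuLi, Et2O, −78 to −45 °C; 4, −78 to −25 °C; then 12, HMPA, THF, −78 to 0 °C; H2O quench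
Reagents that add atoms: none
Why: Lithiodithiane 14 opens oxirane 4 at its CH2 terminus (C10) in Et2O to give alkoxide 15; HMPA/THF then triggers the 1,4-Brook shift of silicon from C9 to O11, which turns C9 into the dithiane-stabilised carbanion 16, and 16 opens the oxirane of 12 by SN2 attack at its unsubstituted carbon C8, forming the C8–C9 bond. The closest known reaction type is the three-component linchpin coupling of a 2-silyl-1,3-dithiane with two different terminal epoxides under solvent-controlled anion relay, an extension of Corey–Seebach dithiane alkylation. No ring is closed; the only ring event is opening of the three-membered oxirane at its CH2 carbon. No stereocentre is created: C11 and C7 are carried in from the two oxiranes, whose C–O centres are untouched because both attacks occur at CH2, and C9 is deliberately left at the ketone oxidation level for step 8. The step needs correct relay timing (secured by withholding HMPA until 4 is consumed), terminal regioselectivity (secured by the bulk of the fully substituted carbanion), and differentiation of O7 from O11 (delivered automatically as free hydroxyl versus silyl ether).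

**Step 7**
Reactants: 17 the bis-dithiane alcohol from step 6
Product: 18 (3S,7S,11R)-1-(benzyloxy)-3,11-bis(tert-butyldimethylsilyloxy)-7-hydroxyicosane-5,9-dione
Conditions: Hg(ClO4)2, CaCO3, THF/H2O (5:1), 0 °C; used crude
Reagents that add atoms: water, O
Why: Dithioacetal hydrolysis, in which thiophilic divalent mercury activates both dithianes and water converts them into the ketones, while CaCO3 buffers the perchloric acid so that the β-hydroxy and β-silyloxy ketone units should neither dehydrate nor lose silicon.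

**Step 8**
Reactants: 18 (3S,7S,11R)-1-(benzyloxy)-3,11-bis(tert-butyldimethylsilyloxy)-7-hydroxyicosane-5,9-dione
Product: 19 (3S,5R,7S,9S,11R)-1-(benzyloxy)-3,11-bis(tert-butyldimethylsilyloxy)icosane-5,7,9-triol
Conditions: Me4NBH(OAc)3 (10 equiv), MeCN/AcOH (1:1), −35 to −20 °C; aq sodium potassium tartrate
Reagents that add atoms: none
Why: Evans–Saksena reduction run in two directions, in which the C7 hydroxyl exchanges onto boron and delivers hydride intramolecularly through a chair six-membered transition state to each flanking β-carbonyl in turn, which should set C5 and C9 both 1,3-anti to C7, the silyl ethers at O3 and O11 being unable to bind boron and therefore not directing.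

**Step 9**
Reactants: 19 (3S,5R,7S,9S,11R)-1-(benzyloxy)-3,11-bis(tert-butyldimethylsilyloxy)icosane-5,7,9-triol
Product: 20 (3S,5R,7S,9S,11R)-3,11-bis(tert-butyldimethylsilyloxy)icosane-1,5,7,9-tetraol
Conditions: H2 (1 atm), 10% Pd/C, EtOAc, rt
Reagents that add atoms: none
Why: Hydrogenolysis of the benzyl ether; the molecule holds no alkene or other reducible group at this stage and the silyl ethers are stable in EtOAc.

**Step 10**
Reactants: 20 (3S,5R,7S,9S,11R)-3,11-bis(tert-butyldimethylsilyloxy)icosane-1,5,7,9-tetraol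
Product: 23 (4R,6R)-4-(tert-butyldimethylsilyloxy)-6-[(2S,4S,6R)-6-(tert-butyldimethylsilyloxy)-2,4-dihydroxypentadecyl]tetrahydro-2H-pyran-2-one, via aldehyde 21 (not isolated), via lactol 22 (not isolated)
Conditions: TEMPO (0.2 equiv), PhI(OAc)2 (3 equiv), CH2Cl2, rt
Reagents that add atoms: none
Why: Oxoammonium oxidation selective for the primary C1 alcohol gives the aldehyde, which only the 1,5-related C5 hydroxyl can trap as a six-membered lactol (6-exo-trig), and the lactol is oxidised again to the δ-lactone while the secondary C7 and C9 hydroxyls are left alone.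

**Step 11**
Reactants: 23 the 4-silyloxy lactone diol from step 10
Product: 24 (4R,6R)-4-(tert-butyldimethylsilyloxy)-6-({(4S,6S)-6-[(2R)-2-(tert-butyldimethylsilyloxy)undecyl]-2,2-dimethyl-1,3-dioxan-4-yl}methyl)tetrahydro-2H-pyran-2-one
Conditions: 2,2-dimethoxypropane, PPTS (cat.), CH2Cl2, rt
Reagents that add atoms: 2,2-dimethoxypropane, COC(C)(C)OC
Why: Acid-catalysed transketalisation of the only free diol (O5 is now in the lactone) gives the anti-1,3-diol acetonide and masks both hydroxyls against conjugate addition to the enoate formed next.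

**Step 12**
Reactants: 24 the acetonide-protected 4-silyloxy lactone from step 11
Product: 25 (6S)-6-({(4S,6S)-6-[(2R)-2-(tert-butyldimethylsilyloxy)undecyl]-2,2-dimethyl-1,3-dioxan-4-yl}methyl)-5,6-dihydro-2H-pyran-2-one
Conditions: DBU (3 equiv), CH2Cl2, rt to 40 °C
Reagents that add atoms: none
Why: E1cB elimination, in which DBU deprotonates C2 and the lactone enolate expels the C3 silanolate to give the conjugated ring alkene (necessarily cis in the six-membered ring), and only the C3 silyloxy group is β to a carbonyl so the C11 silyl ether is untouched.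

**Step 13**
Reactants: 25 the protected dihydropyranone from step 12
Product: 26 (6S)-6-[(2S,4R,6R)-2,4,6-trihydroxypentadecyl]-5,6-dihydro-2H-pyran-2-one
Conditions: HF (48% aq), MeCN, 0 °C to rt
Reagents that add atoms: none
Why: Aqueous HF cleaves the C11 silyl ether through Si–F bond formation and the aqueous acid hydrolyses the strained anti-acetonide, while the unsaturated δ-lactone is stable to non-nucleophilic aqueous acid, so the target should be released with all four stereocentres intact.

**Compound list**
1 | (R)-epichlorohydrin, (2R)-2-(chloromethyl)oxirane | ClC[C@H]1CO1 | starting material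
2 | n-octylmagnesium chloride | CCCCCCCC[Mg]Cl | starting material
3 | (2R)-1-chloroundecan-2-ol | CCCCCCCCC[C@@H](O)CCl | intermediate
4 | (2R)-2-nonyloxirane | CCCCCCCCC[C@@H]1CO1 | intermediate
5 | 1,3-dithiane | C1CSCSC1 | starting material
6 | (2S)-2-[2-(benzyloxy)ethyl]oxirane | c1ccccc1COCC[C@H]2CO2 | starting material
7 | 2-lithio-1,3-dithiane | [Li]C1SCCCS1 | intermediate
8 | (2S)-4-(benzyloxy)-1-(1,3-dithian-2-yl)butan-2-ol | c1ccccc1COCC[C@H](O)CC2SCCCS2 | intermediate
9 | 2-[(2S)-4-(benzyloxy)-2-(tert-butyldimethylsilyloxy)butyl]-1,3-dithiane | c1ccccc1COCC[C@H](O[Si](C)(C)C(C)(C)C)CC2SCCCS2 | intermediate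
10 | 2-lithio-2-[(2S)-4-(benzyloxy)-2-(tert-butyldimethylsilyloxy)butyl]-1,3-dithiane | c1ccccc1COCC[C@H](O[Si](C)(C)C(C)(C)C)CC2([Li])SCCCS2 | intermediate
11 | lithium (2R)-1-chloro-3-{2-[(2S)-4-(benzyloxy)-2-(tert-butyldimethylsilyloxy)butyl]-1,3-dithian-2-yl}propan-2-olate | c1ccccc1COCC[C@H](O[Si](C)(C)C(C)(C)C)CC2(SCCCS2)C[C@@H](O[Li])CCl | intermediate
12 | 2-[(2S)-4-(benzyloxy)-2-(tert-butyldimethylsilyloxy)butyl]-2-[(2R)-oxiran-2-ylmethyl]-1,3-dithiane | c1ccccc1COCC[C@H](O[Si](C)(C)C(C)(C)C)CC2(SCCCS2)C[C@@H]3CO3 | intermediate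
13 | 2-(tert-butyldimethylsilyl)-1,3-dithiane | CC(C)(C)[Si](C)(C)C1SCCCS1 | starting material
14 | 2-lithio-2-(tert-butyldimethylsilyl)-1,3-dithiane | CC(C)(C)[Si](C)(C)C1([Li])SCCCS1 | intermediate
15 | lithium (2R)-1-[2-(tert-butyldimethylsilyl)-1,3-dithian-2-yl]undecan-2-olate | CCCCCCCCC[C@@H](O[Li])CC1(SCCCS1)[Si](C)(C)C(C)(C)C | intermediate
16 | 2-lithio-2-[(2R)-2-(tert-butyldimethylsilyloxy)undecyl]-1,3-dithiane | CCCCCCCCC[C@@H](O[Si](C)(C)C(C)(C)C)CC1([Li])SCCCS1 | intermediate
17 | (2S)-1-{2-[(2S)-4-(benzyloxy)-2-(tert-butyldimethylsilyloxy)butyl]-1,3-dithian-2-yl}-3-{2-[(2R)-2-(tert-butyldimethylsilyloxy)undecyl]-1,3-dithian-2-yl}propan-2-ol | CCCCCCCCC[C@@H](O[Si](C)(C)C(C)(C)C)CC1(SCCCS1)C[C@H](O)CC2(SCCCS2)C[C@@H](O[Si](C)(C)C(C)(C)C)CCOCc3ccccc3 | intermediate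
18 | (3S,7S,11R)-1-(benzyloxy)-3,11-bis(tert-butyldimethylsilyloxy)-7-hydroxyicosane-5,9-dione | CCCCCCCCC[C@@H](O[Si](C)(C)C(C)(C)C)CC(=O)C[C@H](O)CC(=O)C[C@@H](O[Si](C)(C)C(C)(C)C)CCOCc1ccccc1 | intermediate
19 | (3S,5R,7S,9S,11R)-1-(benzyloxy)-3,11-bis(tert-butyldimethylsilyloxy)icosane-5,7,9-triol | CCCCCCCCC[C@@H](O[Si](C)(C)C(C)(C)C)C[C@@H](O)C[C@H](O)C[C@@H](O)C[C@@H](O[Si](C)(C)C(C)(C)C)CCOCc1ccccc1 | intermediate
20 | (3S,5R,7S,9S,11R)-3,11-bis(tert-butyldimethylsilyloxy)icosane-1,5,7,9-tetraol | CCCCCCCCC[C@@H](O[Si](C)(C)C(C)(C)C)C[C@@H](O)C[C@H](O)C[C@@H](O)C[C@@H](O[Si](C)(C)C(C)(C)C)CCO | intermediate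
21 | (3R,5R,7S,9S,11R)-3,11-bis(tert-butyldimethylsilyloxy)-5,7,9-trihydroxyicosanal | CCCCCCCCC[C@@H](O[Si](C)(C)C(C)(C)C)C[C@@H](O)C[C@H](O)C[C@@H](O)C[C@@H](O[Si](C)(C)C(C)(C)C)CC=O | intermediate
22 | (4R,6R)-4-(tert-butyldimethylsilyloxy)-6-[(2S,4S,6R)-6-(tert-butyldimethylsilyloxy)-2,4-dihydroxypentadecyl]tetrahydro-2H-pyran-2-ol (anomeric mixture) | CCCCCCCCC[C@@H](O[Si](C)(C)C(C)(C)C)C[C@@H](O)C[C@H](O)C[C@@H]1C[C@@H](O[Si](C)(C)C(C)(C)C)CC(O)O1 | intermediate
23 | (4R,6R)-4-(tert-butyldimethylsilyloxy)-6-[(2S,4S,6R)-6-(tert-butyldimethylsilyloxy)-2,4-dihydroxypentadecyl]tetrahydro-2H-pyran-2-one | CCCCCCCCC[C@@H](O[Si](C)(C)C(C)(C)C)C[C@@H](O)C[C@H](O)C[C@@H]1C[C@@H](O[Si](C)(C)C(C)(C)C)CC(=O)O1 | intermediate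
24 | (4R,6R)-4-(tert-butyldimethylsilyloxy)-6-({(4S,6S)-6-[(2R)-2-(tert-butyldimethylsilyloxy)undecyl]-2,2-dimethyl-1,3-dioxan-4-yl}methyl)tetrahydro-2H-pyran-2-one | CCCCCCCCC[C@@H](O[Si](C)(C)C(C)(C)C)C[C@@H]1C[C@@H](C[C@@H]2C[C@@H](O[Si](C)(C)C(C)(C)C)CC(=O)O2)OC(C)(C)O1 | intermediate
25 | (6S)-6-({(4S,6S)-6-[(2R)-2-(tert-butyldimethylsilyloxy)undecyl]-2,2-dimethyl-1,3-dioxan-4-yl}methyl)-5,6-dihydro-2H-pyran-2-one | CCCCCCCCC[C@@H](O[Si](C)(C)C(C)(C)C)C[C@@H]1C[C@@H](C[C@@H]2CC=CC(=O)O2)OC(C)(C)O1 | intermediate
26 | (6S)-6-[(2S,4R,6R)-2,4,6-trihydroxypentadecyl]-5,6-dihydro-2H-pyran-2-one | CCCCCCCCC[C@@H](O)C[C@@H](O)C[C@H](O)C[C@@H]1CC=CC(=O)O1 | target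

**Step count**
Total steps: 13. Longest linear sequence: 11 (steps 3, 4, 5, 6, 7, 8, 9, 10, 11, 12, 13).

**Steps most likely to fail**

Step 6 (key union). What may go wrong: the silyl migration may be incomplete or reversed, or carbanion 16 may be protonated before it reaches the hindered oxirane of 12, so that the two halves are recovered uncoupled. Fallback: a stepwise Corey–Seebach route with a preformed nucleophile. Setting out from 4, opening with 2-lithio-1,3-dithiane (1,3-dithiane, n-BuLi, THF, −20 °C) would give (2R)-1-(1,3-dithian-2-yl)undecan-2-ol F1. Silylation (TBSCl, imidazole, DMF) would give 2-[(2R)-2-(tert-butyldimethylsilyloxy)undecyl]-1,3-dithiane F2, a stable compound that can be purified. Deprotonation of F2 (t-BuLi, THF/HMPA, −78 °C) generates 16 without any relay, and addition of 12 brings the route back at 17.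

Step 8 (two-directional reduction). What may go wrong: after the first hydride delivery the C7 oxygen may stay locked in a cyclic borate with the new carbinol oxygen, so that the second carbonyl is reduced slowly and without direction, with loss of facial selectivity. Fallback: replace tethered hydride delivery by electron-transfer reduction. Setting out from 18, SmI2 (excess) in THF/MeOH at 0 °C is a known anti-selective reduction of β-hydroxy ketones in which the C7 hydroxyl chelates the samarium of each ketyl and is not consumed, so both carbonyls can be reduced in turn. This returns directly at 19 and makes no new compound.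

Step 12 (elimination). What may go wrong: silanolate is a poor leaving group, so the E1cB step may stall, and forcing base may open the product lactone by vinylogous elimination to a dienoic acid. Fallback: exchange the leaving group. Setting out from 24, HF·pyridine buffered with pyridine in THF would remove both silyl groups to give the 3,11-diol acetonide lactone F3. Boc2O, DMAP and Et3N in CH2Cl2 would give the bis(tert-butyl carbonate) F4, whose C3 carbonate is β to the lactone carbonyl and should eliminate on treatment with DBU in CH2Cl2 to the unsaturated lactone C11 tert-butyl carbonate F5. TFA/H2O would then cleave the carbonate and the acetonide, returning to the route at 26.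

**Further compounds**
F1 | step 6 | (2R)-1-(1,3-dithian-2-yl)undecan-2-ol | CCCCCCCCC[C@@H](O)CC1SCCCS1
F2 | step 6 | 2-[(2R)-2-(tert-butyldimethylsilyloxy)undecyl]-1,3-dithiane | CCCCCCCCC[C@@H](O[Si](C)(C)C(C)(C)C)CC1SCCCS1
F0 | step 8 | none | none
F3 | step 12 | 3,11-diol corresponding to 24 (both silyl groups removed, acetonide and lactone kept, configuration as in 24) | CCCCCCCCC[C@@H](O)C[C@@H]1C[C@@H](C[C@@H]2C[C@@H](O)CC(=O)O2)OC(C)(C)O1
F4 | step 12 | bis(tert-butyl carbonate) of F3 at O3 and O11 | CCCCCCCCC[C@@H](OC(=O)OC(C)(C)C)C[C@@H]1C[C@@H](C[C@@H]2C[C@@H](OC(=O)OC(C)(C)C)CC(=O)O2)OC(C)(C)O1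
F5 | step 12 | acetonide-protected dihydropyranone carrying a tert-butyl carbonate at O11 | CCCCCCCCC[C@@H](OC(=O)OC(C)(C)C)C[C@@H]1C[C@@H](C[C@@H]2CC=CC(=O)O2)OC(C)(C)O1
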